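**Assumption:** germacrane numbering is used for ring positions (C1–C10 ring, C11–C13 lactone carbons, C14 ester carbon, C15 methyl); the target is (4R,5R,6S,7R,8S,9S) with a (2S,3R)-2,3-dimethyloxirane-2-carbonyl group on O8.

## Retrosynthetic overview

1. Target 31 ⇐ 4,5-epoxidation of macrocyclic triene 30 ⇐ O9-acetylation, then O8-acylation with epoxy acid 20, of diol 27 ⇐ acetonide 26.
2. 26 ⇐ ring-closing metathesis at C2=C3 (closes the 10-membered ring) of 25 ⇐ α-methylenation of lactone 22.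
3. Key disconnection C7–C8: decarboxylative radical conjugate addition of the dioxolan-4-yl radical from acid 17 to butenolide 6; this sets C7 and C8.
4. 6 ⇐ enynal 2 + methyl propiolate 3; 17 ⇐ iodo dienoate 10 + glyceraldehyde acetonide 11 (sets C9); 20 ⇐ Sharpless epoxidation of 18.
5. Ring order: butenolide, then the temporary dioxolane, then the 10-membered carbocycle, then the 4,5-epoxide.

## Route

Step 1
Reactants: 1 (2E)-3-methylpent-2-en-4-yn-1-ol
Product: 2 (2E)-3-methylpent-2-en-4-ynal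
Conditions: MnO2 (10 equiv), CH2Cl2, rt
Reagents that add atoms: none
Why: Allylic oxidation with MnO2 touches only the allylic primary alcohol, so the E-alkene and the terminal alkyne survive.

Step 2
Reactants: 2 (2E)-3-methylpent-2-en-4-ynal; 3 methyl propiolate
Product: 4 methyl (4R,5E)-4-hydroxy-6-methylocta-5-en-2,7-diynoate
Conditions: Me2Zn (3 equiv), 3 (3 equiv), (S,S)-ProPhenol (20 mol%), Ph3P=O (40 mol%), toluene, 0 °C
Reagents that add atoms: none
Why: Catalytic asymmetric zinc alkynylation (ProPhenol): the more acidic propiolate C–H is zincated in preference to the enyne C–H and adds to one face of the enal, setting C6 as the 4R carbinol (ligand enantiomer chosen for this sense).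

Step 3
Reactants: 4 methyl (4R,5E)-4-hydroxy-6-methylocta-5-en-2,7-diynoate
Product: 6 (5S)-5-[(1E)-2-methylbuta-1,3-dien-1-yl]furan-2(5H)-one, via hydroxy trienoate 5 (not isolated)
Conditions: H2 (1 atm), Pd/CaCO3 poisoned with Pb(OAc)2, quinoline, EtOAc, rt; then PPTS (cat.), CH2Cl2, rt
Reagents that add atoms: none
Why: Lindlar semihydrogenation gives the (Z)-enoate, whose γ-hydroxyl closes the butenolide with loss of methanol, and converts the terminal alkyne into the vinyl group without touching C6.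

Step 4
Reactants: 7 (2-methylprop-1-en-1-yl)magnesium bromide; 3 methyl propiolate
Product: 10 methyl (2Z)-2-iodo-5-methylhexa-2,4-dienoate, via alkenylcopper 8 (not isolated), via vinylcopper adduct 9 (not isolated)
Conditions: CuBr·SMe2 (1 equiv), THF, −40 °C; 3, −78 °C; then I2, THF, −78 → 0 °C
Reagents that add atoms: iodine, [I][I]
Why: Syn-carbocupration of the propiolate puts the alkenyl group and copper cis, and iodinolysis of the C–Cu bond with retention gives the iodide with the alkenyl group trans to the ester.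

Step 5
Reactants: 10 methyl (2Z)-2-iodo-5-methylhexa-2,4-dienoate; 11 (4R)-2,2-dimethyl-1,3-dioxolane-4-carbaldehyde
Product: 13 methyl (2E)-2-{(S)-[(4R)-2,2-dimethyl-1,3-dioxolan-4-yl](hydroxy)methyl}-5-methylhexa-2,4-dienoate, via alkenylchromium dichloride 12 (not isolated)
Conditions: CrCl2 (4 equiv), NiCl2 (2 mol%), DMF, rt
Reagents that add atoms: none
Why: Nozaki–Hiyama–Kishi coupling: the alkenylchromium keeps its alkene geometry and adds to the α-alkoxy aldehyde with Felkin–Anh (anti) selectivity, setting C9 as S, the minor syn isomer being removed by chromatography.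

Step 6
Reactants: 13 methyl (2E)-2-{(S)-[(4R)-2,2-dimethyl-1,3-dioxolan-4-yl](hydroxy)methyl}-5-methylhexa-2,4-dienoate
Product: 14 methyl (2E)-5-methyl-2-[(1S,2R)-1,2,3-trihydroxypropyl]hexa-2,4-dienoate
Conditions: AcOH/H2O (4:1), rt
Reagents that add atoms: none
Why: Acid hydrolysis of the terminal acetonide under conditions mild enough to leave the dienoate and the allylic alcohol intact.

Step 7
Reactants: 14 methyl (2E)-5-methyl-2-[(1S,2R)-1,2,3-trihydroxypropyl]hexa-2,4-dienoate
Product: 16 (2S,3S,4E)-2,3-dihydroxy-4-(methoxycarbonyl)-7-methylocta-4,6-dienoic acid, via hydroxy aldehyde 15 (not isolated)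
Conditions: TEMPO (20 mol%), PhI(OAc)2 (2.2 equiv), MeCN/H2O (1:1), rt
Reagents that add atoms: water, O
Why: TEMPO/PhI(OAc)2 oxidation is selective for the primary alcohol and, in water, carries the aldehyde hydrate on to the acid while both secondary alcohols remain.

Step 8
Reactants: 16 (2S,3S,4E)-2,3-dihydroxy-4-(methoxycarbonyl)-7-methylocta-4,6-dienoic acid
Product: 17 (4S,5S)-5-[(2E)-1-methoxy-5-methyl-1-oxohexa-2,4-dien-2-yl]-2,2-dimethyl-1,3-dioxolane-4-carboxylic acid
Conditions: 2,2-dimethoxypropane, PPTS (cat.), acetone, rt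
Reagents that add atoms: 2,2-dimethoxypropane, COC(C)(C)OC
Why: Ketalization of the vicinal diol gives the cis-dioxolane; the C8 configuration no longer matters because C8 becomes a radical centre in step 11.

Step 9
Reactants: 18 (2E)-2-methylbut-2-en-1-ol
Product: 19 [(2R,3R)-2,3-dimethyloxiran-2-yl]methanol
Conditions: Ti(OiPr)4 (5 mol%), D-(−)-diethyl tartrate (6 mol%), t-BuOOH, 4 Å molecular sieves, CH2Cl2, −20 °C
Reagents that add atoms: tert-butyl hydroperoxide, CC(C)(C)OO
Why: Sharpless asymmetric epoxidation with D-(−)-diethyl tartrate delivers oxygen to the face of the E-allylic alcohol that gives the (2R,3R)-epoxy alcohol.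

Step 10
Reactants: 19 [(2R,3R)-2,3-dimethyloxiran-2-yl]methanol
Product: 20 (2S,3R)-2,3-dimethyloxirane-2-carboxylic acid
Conditions: RuCl3 (2 mol%), NaIO4 (3 equiv), CCl4/MeCN/H2O, rt
Reagents that add atoms: sodium periodate, [Na+].[O-]I(=O)(=O)=O
Why: Ruthenium tetroxide oxidation (RuCl3/NaIO4) takes the primary alcohol to the acid without opening the epoxide, and the C2 descriptor changes to S only through CIP priorities.

Step 11
Reactants: 17 (4S,5S)-5-[(2E)-1-methoxy-5-methyl-1-oxohexa-2,4-dien-2-yl]-2,2-dimethyl-1,3-dioxolane-4-carboxylic acid; 6 (5S)-5-[(1E)-2-methylbuta-1,3-dien-1-yl]furan-2(5H)-one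
Product: 22 trans-dioxolane lactone adduct (C7–C8 bond formed), via N-acyloxyphthalimide 21 (not isolated)
Conditions: N-hydroxyphthalimide, N,N′-diisopropylcarbodiimide, DMAP (cat.), CH2Cl2, rt; then 6 (2 equiv), Ru(bpy)3(PF6)2 (1 mol%), Hantzsch ester (1.5 equiv), iPr2NEt·HBF4 (1 equiv), CH2Cl2, blue LEDs, rt
Reagents that add atoms: none
Why: Decarboxylative Giese reaction: single-electron reduction of the N-acyloxyphthalimide releases CO2 and the dioxolan-4-yl radical, which adds to C7 of the butenolide anti to the C6 dienyl group and forms its new bond trans to the C9 substituent on the dioxolane, so C7 and C8 are set while C9 is retained; Hantzsch ester quenches the adduct radical and the low triplet energy of Ru(bpy)3(PF6)2 avoids diene isomerization.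

Step 12
Reactants: 22 trans-dioxolane lactone adduct
Product: 25 α-methylene lactone, via Mannich base 23 (not isolated), via ammonium iodide 24 (not isolated)
Conditions: LiN(SiMe3)2, THF, −78 °C; CH2=NMe2+ I−, −78 → 0 °C; then MeI, MeOH, rt; then aq. NaHCO3, CH2Cl2
Reagents that add atoms: N,N-dimethylmethyleneiminium iodide (Eschenmoser's salt), C=[N+](C)C.[I-]
Why: α-Methylenation: the kinetic lithium enolate of the lactone undergoes a Mannich reaction with Eschenmoser's salt, and quaternization followed by base-induced elimination of trimethylamine gives the exocyclic methylene without touching C7.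

Step 13
Reactants: 25 α-methylene lactone
Product: 26 10-membered (1(10)E,2Z,4E)-triene lactone acetonide
Conditions: second-generation Grubbs catalyst (15 mol%), toluene (1 mM), 80 °C
Reagents that add atoms: none
Why: Ring-closing metathesis between the terminal vinyl group and the isopropylidene terminus forms C2=C3 with loss of 2-methylpropene; the 10-membered ring accommodates only the Z-alkene, and the E-configured C4=C5 unit makes a competing six-membered closure onto the methylene lactone impossible.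

Step 14
Reactants: 26 10-membered triene lactone acetonide
Product: 27 macrocyclic 8,9-diol
Conditions: AcOH/H2O/THF (3:1:1), 45 °C
Reagents that add atoms: none
Why: Acid hydrolysis of the trans-fused acetonide, carried out before any acid-labile epoxide is present in the ring.

Step 15
Reactants: 27 macrocyclic 8,9-diol
Product: 28 9-O-acetyl 8-hydroxy macrocycle
Conditions: Ac2O (1.05 equiv), 2,4,6-collidine, CH2Cl2, −40 → 0 °C
Reagents that add atoms: acetic anhydride, CC(=O)OC(C)=O
Why: Regioselective acylation: the allylic C9 hydroxyl beside the planar C10 is less hindered than the C8 hydroxyl beside the ring-fusion carbon C7 and is acetylated first with one equivalent of anhydride at low temperature.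

Step 16
Reactants: 28 9-O-acetyl 8-hydroxy macrocycle; 20 (2S,3R)-2,3-dimethyloxirane-2-carboxylic acid
Product: 30 macrocyclic triene diester, via mixed anhydride 29 (not isolated)
Conditions: 20, 2,4,6-trichlorobenzoyl chloride, Et3N, toluene, rt; then 28, DMAP, toluene, 40 °C
Reagents that add atoms: none
Why: Yamaguchi esterification: the mixed anhydride of the hindered epoxy acid acylates the remaining C8 hydroxyl under DMAP catalysis with retention at C8 and at both epoxide carbons.

Step 17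
Reactants: 30 macrocyclic triene diester
Product: 31 target
Conditions: mCPBA (1.1 equiv), NaHCO3, CH2Cl2, 0 °C
Reagents that add atoms: 3-chloroperoxybenzoic acid, OOC(=O)c1cccc(Cl)c1
Why: Prilezhaev epoxidation: the peracid attacks the only electron-rich alkene (trisubstituted C4=C5; all others are conjugated to carbonyl groups) from the exposed outer face of the E-alkene in the 10-membered ring, anti to the lactone as in related germacranolides, giving the (4R,5R)-epoxide.

## Compound list

1 | (2E)-3-methylpent-2-en-4-yn-1-ol | C#C/C(C)=C/CO | starting material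
2 | (2E)-3-methylpent-2-en-4-ynal | C#C/C(C)=C/C=O | intermediate
3 | methyl prop-2-ynoate (methyl propiolate) | C#CC(=O)OC | starting material
4 | methyl (4R,5E)-4-hydroxy-6-methylocta-5-en-2,7-diynoate | O[C@H](/C=C(\C)C#C)C#CC(=O)OC | intermediate
5 | methyl (2Z,4S,5E)-4-hydroxy-6-methylocta-2,5,7-trienoate | O[C@H](/C=C(\C)C=C)/C=C\C(=O)OC | intermediate
6 | (5S)-5-[(1E)-2-methylbuta-1,3-dien-1-yl]furan-2(5H)-one | O=C1O[C@H](/C=C(\C)C=C)C=C1 | intermediate
7 | (2-methylprop-1-en-1-yl)magnesium bromide | CC(C)=C[Mg]Br | starting material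
8 | (2-methylprop-1-en-1-yl)copper | CC(C)=C[Cu] | intermediate
9 | [(1Z)-1-(methoxycarbonyl)-4-methylpenta-1,3-dien-1-yl]copper | COC(=O)/C([Cu])=C/C=C(C)C | intermediate
10 | methyl (2Z)-2-iodo-5-methylhexa-2,4-dienoate | COC(=O)/C(I)=C/C=C(C)C | intermediate
11 | (4R)-2,2-dimethyl-1,3-dioxolane-4-carbaldehyde (acetonide-protected D-glyceraldehyde) | CC1(C)OC[C@H](C=O)O1 | starting material
12 | dichloro[(1Z)-1-(methoxycarbonyl)-4-methylpenta-1,3-dien-1-yl]chromium | COC(=O)/C(=C/C=C(C)C)[Cr](Cl)Cl | intermediate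
13 | methyl (2E)-2-{(S)-[(4R)-2,2-dimethyl-1,3-dioxolan-4-yl](hydroxy)methyl}-5-methylhexa-2,4-dienoate | COC(=O)/C(=C/C=C(C)C)[C@H](O)[C@H]1COC(C)(C)O1 | intermediate
14 | methyl (2E)-5-methyl-2-[(1S,2R)-1,2,3-trihydroxypropyl]hexa-2,4-dienoate | COC(=O)/C(=C/C=C(C)C)[C@H](O)[C@H](O)CO | intermediate
15 | methyl (2E)-2-[(1S,2S)-1,2-dihydroxy-3-oxopropyl]-5-methylhexa-2,4-dienoate | COC(=O)/C(=C/C=C(C)C)[C@H](O)[C@H](O)C=O | intermediate
16 | (2S,3S,4E)-2,3-dihydroxy-4-(methoxycarbonyl)-7-methylocta-4,6-dienoic acid | COC(=O)/C(=C/C=C(C)C)[C@H](O)[C@H](O)C(=O)O | intermediate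
17 | (4S,5S)-5-[(2E)-1-methoxy-5-methyl-1-oxohexa-2,4-dien-2-yl]-2,2-dimethyl-1,3-dioxolane-4-carboxylic acid (cis-dioxolane) | COC(=O)/C(=C/C=C(C)C)[C@@H]1OC(C)(C)O[C@@H]1C(=O)O | intermediate
18 | (2E)-2-methylbut-2-en-1-ol | C/C=C(\C)CO | starting material
19 | [(2R,3R)-2,3-dimethyloxiran-2-yl]methanol | OC[C@@]1(C)O[C@@H]1C | intermediate
20 | (2S,3R)-2,3-dimethyloxirane-2-carboxylic acid | OC(=O)[C@@]1(C)O[C@@H]1C | intermediate
21 | 1,3-dioxoisoindolin-2-yl (4S,5S)-5-[(2E)-1-methoxy-5-methyl-1-oxohexa-2,4-dien-2-yl]-2,2-dimethyl-1,3-dioxolane-4-carboxylate | COC(=O)/C(=C/C=C(C)C)[C@@H]1OC(C)(C)O[C@@H]1C(=O)ON1C(=O)c2ccccc2C1=O | intermediate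
22 | methyl (2E)-2-[(4S,5S)-2,2-dimethyl-5-{(2R,3S)-2-[(1E)-2-methylbuta-1,3-dien-1-yl]-5-oxooxolan-3-yl}-1,3-dioxolan-4-yl]-5-methylhexa-2,4-dienoate (trans-dioxolane) | O=C1O[C@H](/C=C(\C)C=C)[C@H](C1)[C@@H]2OC(C)(C)O[C@H]2/C(C(=O)OC)=C\C=C(C)C | intermediate
23 | 4-[(dimethylamino)methyl] derivative of 22 (Mannich base; configuration at the oxolane C4 not defined) | CN(C)CC1C(=O)O[C@H](/C=C(\C)C=C)[C@H]1[C@@H]2OC(C)(C)O[C@H]2/C(C(=O)OC)=C\C=C(C)C | intermediate
24 | trimethylammoniomethyl iodide derived from 23 | C[N+](C)(C)CC1C(=O)O[C@H](/C=C(\C)C=C)[C@H]1[C@@H]2OC(C)(C)O[C@H]2/C(C(=O)OC)=C\C=C(C)C.[I-] | intermediate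
25 | methyl (2E)-2-[(4S,5S)-2,2-dimethyl-5-{(2R,3S)-4-methylidene-2-[(1E)-2-methylbuta-1,3-dien-1-yl]-5-oxooxolan-3-yl}-1,3-dioxolan-4-yl]-5-methylhexa-2,4-dienoate | C=C1C(=O)O[C@H](/C=C(\C)C=C)[C@H]1[C@@H]2OC(C)(C)O[C@H]2/C(C(=O)OC)=C\C=C(C)C | intermediate
26 | methyl (1(10)E,2Z,4E,6R,7S,8S,9S)-8,9-(isopropylidenedioxy)germacra-1(10),2,4,11(13)-tetraen-12,6-olid-14-oate | C=C1C(=O)O[C@H]2[C@H]1[C@@H]3OC(C)(C)O[C@H]3/C(C(=O)OC)=C\C=C/C(C)=C/2 | intermediate
27 | methyl (1(10)E,2Z,4E,6R,7R,8S,9S)-8,9-dihydroxygermacra-1(10),2,4,11(13)-tetraen-12,6-olid-14-oate | C=C1C(=O)O[C@H]2[C@H]1[C@H](O)[C@@H](O)/C(C(=O)OC)=C\C=C/C(C)=C/2 | intermediate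
28 | methyl (1(10)E,2Z,4E,6R,7R,8S,9S)-9-acetoxy-8-hydroxygermacra-1(10),2,4,11(13)-tetraen-12,6-olid-14-oate | C=C1C(=O)O[C@H]2[C@H]1[C@H](O)[C@@H](OC(C)=O)/C(C(=O)OC)=C\C=C/C(C)=C/2 | intermediate
29 | (2S,3R)-2,3-dimethyloxirane-2-carboxylic 2,4,6-trichlorobenzoic anhydride | O=C(OC(=O)c1c(Cl)cc(Cl)cc1Cl)[C@@]1(C)O[C@@H]1C | intermediate
30 | methyl (1(10)E,2Z,4E,6R,7S,8S,9S)-9-acetoxy-8-{[(2S,3R)-2,3-dimethyloxiran-2-yl]carbonyloxy}germacra-1(10),2,4,11(13)-tetraen-12,6-olid-14-oate | C=C1C(=O)O[C@H]2[C@H]1[C@H](OC(=O)[C@@]3(C)O[C@@H]3C)[C@@H](OC(C)=O)/C(C(=O)OC)=C\C=C/C(C)=C/2 | intermediate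
31 | methyl (1(10)E,2Z,4R,5R,6S,7R,8S,9S)-9-acetoxy-8-{[(2S,3R)-2,3-dimethyloxiran-2-yl]carbonyloxy}-4,5-epoxygermacra-1(10),2,11(13)-trien-12,6-olid-14-oate | C=C1C(=O)O[C@H]2[C@H]1[C@H](OC(=O)[C@@]1(C)O[C@@H]1C)[C@@H](OC(C)=O)/C(C(=O)OC)=C\C=C/[C@@]1(C)O[C@H]21 | target

## Step count and risks

Total step count: 17. Longest linear sequence: 12 steps (7 → 10 → 13 → 14 → 16 → 17 → 22 → 25 → 26 → 27 → 28 → 30 → 31).

The three steps most likely to fail are steps 13, 15 and 17.

**Step 13 (ring closure).** The metathesis must form a strained 10-membered (Z,Z,E)-triene from a trisubstituted alkene terminus while the C8–C9 torsion is locked by the trans-fused ketal. The fallback sets out from 25 and closes the ring on a flexible substrate. Aqueous acetic acid removes the acetonide to give the open-chain diol F1. Et3SiOTf and 2,6-lutidine give the bis(triethylsilyl) ether F2. Ring-closing metathesis with the same catalyst gives the macrocyclic bis(triethylsilyl) ether F3. HF·pyridine then frees both hydroxyls, and the route is rejoined at diol 27.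

**Step 15 (selective acetylation).** The two secondary hydroxyls of 27 may not be differentiated well enough by acetic anhydride, or the acetyl group may migrate from O9 to O8 during step 16. The fallback sets out from 27 and reverses the order of the two acylations with a temporary, non-migrating group. The bulkier Et3SiCl with imidazole at −40 °C gives the 9-O-triethylsilyl ether F4. Yamaguchi esterification with 20 gives the 8-O-acyl 9-O-silyl compound F5. Buffered HF·pyridine gives the 9-hydroxy 8-ester F6. Acetylation with Ac2O and DMAP rejoins the route at 30.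

**Step 17 (epoxidation).** The peracid may attack the wrong face of C4=C5 if the ring conformation differs from that of the germacranolide models. The fallback sets out from 30 and delivers oxygen to the opposite face. NBS in THF/H2O adds bromine from the exposed face and water anti at the tertiary carbon to give the bromohydrin F7 (OH at C4, Br at C5). Ag2O closes the epoxide with inversion at C5, and the route comes back at the target 31.

## Further compounds

F1 | step 13 | methyl (2E)-2-[(1S,2S)-1,2-dihydroxy-2-{(2R,3R)-4-methylidene-2-[(1E)-2-methylbuta-1,3-dien-1-yl]-5-oxooxolan-3-yl}ethyl]-5-methylhexa-2,4-dienoate (open-chain diol) | C=C1C(=O)O[C@H](/C=C(\C)C=C)[C@H]1[C@H](O)[C@@H](O)/C(C(=O)OC)=C\C=C(C)C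
F2 | step 13 | bis(triethylsilyl) ether of F1 | C=C1C(=O)O[C@H](/C=C(\C)C=C)[C@H]1[C@H](O[Si](CC)(CC)CC)[C@@H](O[Si](CC)(CC)CC)/C(C(=O)OC)=C\C=C(C)C
F3 | step 13 | methyl (1(10)E,2Z,4E,6R,7S,8S,9S)-8,9-bis(triethylsilyloxy)germacra-1(10),2,4,11(13)-tetraen-12,6-olid-14-oate | C=C1C(=O)O[C@H]2[C@H]1[C@H](O[Si](CC)(CC)CC)[C@@H](O[Si](CC)(CC)CC)/C(C(=O)OC)=C\C=C/C(C)=C/2
F4 | step 15 | 9-O-triethylsilyl ether of diol 27 | C=C1C(=O)O[C@H]2[C@H]1[C@H](O)[C@@H](O[Si](CC)(CC)CC)/C(C(=O)OC)=C\C=C/C(C)=C/2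
F5 | step 15 | 8-O-[(2S,3R)-2,3-dimethyloxirane-2-carbonyl] 9-O-triethylsilyl derivative of 27 | C=C1C(=O)O[C@H]2[C@H]1[C@H](OC(=O)[C@@]3(C)O[C@@H]3C)[C@@H](O[Si](CC)(CC)CC)/C(C(=O)OC)=C\C=C/C(C)=C/2
F6 | step 15 | 8-O-[(2S,3R)-2,3-dimethyloxirane-2-carbonyl] 9-hydroxy derivative of 27 | C=C1C(=O)O[C@H]2[C@H]1[C@H](OC(=O)[C@@]3(C)O[C@@H]3C)[C@@H](O)/C(C(=O)OC)=C\C=C/C(C)=C/2
F7 | step 17 | 5-bromo-4-hydroxy bromohydrin of 30 (anti addition across C4=C5) | C=C1C(=O)O[C@H]2[C@H]1[C@H](OC(=O)[C@@]3(C)O[C@@H]3C)[C@@H](OC(C)=O)/C(C(=O)OC)=C\C=C/[C@@](C)(O)[C@H]2Br
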